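## Retrosynthetic overview

1. Target ⇒ its tris-TBS ether ⇒ one open-chain precursor with a 3-alkylcyclobutenone at the chain end and an ethynyl ether on the ring-B oxygen. A thermal vinylketene/ynol ether benzannulation cascade builds ring A and closes the 22-membered ring in the same operation.
2. Cyclobutenone ⇒ chain-end Grignard reagent + a 3-alkoxycyclobutenone; ethynyl ether ⇒ aryl dichlorovinyl ether (trichloroethylene, then n-BuLi).
3. (R)-Benzylic carbinol ⇒ catalytic enantioselective addition of a C13 (Z)-alkenyl Grignard reagent to a gallaldehyde-derived aldehyde; the C13 piece ⇒ Wittig union of a C6 ylide and a C7 aldehyde.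
4. Ring order: ring B is bought; ring A and the macrocycle are formed together in the last step.

Assumption: TBS = tert-butyldimethylsilyl; the four starting materials numbered in the steps are taken as catalogue compounds.

## Route

Step 1
Reactants: 1 1-bromo-6-chlorohexane
Product: 2 (6-chlorohexyl)triphenylphosphonium bromide
Conditions: PPh3, MeCN, reflux, 24 h
Reagents that add atoms: triphenylphosphine, c1ccc(cc1)P(c1ccccc1)c1ccccc1
Why: SN2 quaternisation of PPh3 takes place selectively at the primary C–Br bond, the C–Cl bond being far less reactive (phosphonium salt formation).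

Step 2
Reactants: 3 ethyl 7-bromoheptanoate
Product: 4 7-bromoheptanal
Conditions: i-Bu2AlH (1.05 equiv), CH2Cl2, −78 °C; aq. KNaC4H4O6
Reagents that add atoms: none
Why: At −78 °C the ester is reduced only as far as the tetrahedral aluminium hemiacetal, which releases the aldehyde on work-up (low-temperature ester half-reduction); the primary bromide is untouched.

Step 3
Reactants: 2 (6-chlorohexyl)triphenylphosphonium bromide, 4 7-bromoheptanal
Product: 6 (Z)-13-bromo-1-chlorotridec-6-ene, via ylide 5 (not isolated)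
Conditions: 2, NaN(SiMe3)2, THF, −78 → −40 °C; then 4, −78 °C → rt
Reagents that add atoms: none
Why: Wittig reaction of a salt-free non-stabilised ylide with an unbranched aldehyde gives the cis-alkene under kinetic control (typically ≥ 95:5 Z:E), and at −78 °C the ylide is trapped by the aldehyde long before it can alkylate either halide.

Step 4
Reactants: 7 3,4,5-trihydroxybenzaldehyde
Product: 9 3,5-bis(tert-butyldimethylsilyloxy)-4-[(E)-1,2-dichloroethenyloxy]benzaldehyde, via diol 8 (not isolated)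
Conditions: K2CO3 (1.1 equiv), Cl2C=CHCl (1.5 equiv), DMF, 60 °C; then imidazole, TBSCl (2.4 equiv), rt
Reagents that add atoms: trichloroethylene, ClC=C(Cl)Cl; tert-butyldimethylsilyl chloride, CC(C)(C)[Si](C)(C)Cl
Why: With one equivalent of base only the most acidic 4-OH (para to the formyl group) is ionised and adds anti to dichloroacetylene formed in situ, giving the (E)-1,2-dichlorovinyl ether (Greene dichlorovinyl ether synthesis); the two remaining phenols are then silylated in the same DMF solution (imidazole-promoted silylation).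

Step 5
Reactants: 6 (Z)-13-bromo-1-chlorotridec-6-ene, 9 3,5-bis(tert-butyldimethylsilyloxy)-4-[(E)-1,2-dichloroethenyloxy]benzaldehyde
Product: 12 (1R,8Z)-1-{3,5-bis(tert-butyldimethylsilyloxy)-4-[(E)-1,2-dichloroethenyloxy]phenyl}-14-chlorotetradec-8-en-1-ol, via alkylmagnesium bromide 10 (not isolated), via alkyltitanium triisopropoxide 11 (not isolated)
Conditions: 6, Mg, Et2O, 35 °C; Ti(OiPr)4, CH2Cl2, −78 °C; then 9, (R)-3-(3,5-diphenylphenyl)-H8-BINOL (5 mol %), Ti(OiPr)4, CH2Cl2, 0 °C; 1 M HCl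
Reagents that add atoms: none
Why: Mg inserts into C–Br and leaves C–Cl, and the derived RTi(OiPr)3 adds to the aldehyde on the chiral (BINOLate)Ti(OiPr)2 species formed in situ (catalytic enantioselective Grignard/titanium alkylation of aryl aldehydes), the (R)-ligand delivering the alkyl group to the Re face to set the (R)-carbinol (≥ 90% ee expected; sense and ee to be confirmed by Mosher ester analysis).

Step 6
Reactants: 12 (1R,8Z)-1-{3,5-bis(tert-butyldimethylsilyloxy)-4-[(E)-1,2-dichloroethenyloxy]phenyl}-14-chlorotetradec-8-en-1-ol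
Product: 13 (1R,8Z)-1-{3,5-bis(tert-butyldimethylsilyloxy)-4-[(E)-1,2-dichloroethenyloxy]phenyl}-1-(tert-butyldimethylsilyloxy)-14-chlorotetradec-8-ene
Conditions: TBSCl, imidazole, DMAP (cat.), DMF, 35 °C
Reagents that add atoms: tert-butyldimethylsilyl chloride, CC(C)(C)[Si](C)(C)Cl
Why: Imidazole-promoted O-silylation masks the carbinol, which would otherwise trap the ketene of the last step, without touching the C–O stereocenter.

Step 7
Reactants: 13 (1R,8Z)-1-{3,5-bis(tert-butyldimethylsilyloxy)-4-[(E)-1,2-dichloroethenyloxy]phenyl}-1-(tert-butyldimethylsilyloxy)-14-chlorotetradec-8-ene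
Product: 16 (1R,8Z)-1-[3,5-bis(tert-butyldimethylsilyloxy)-4-(ethynyloxy)phenyl]-1-(tert-butyldimethylsilyloxy)-14-chlorotetradec-8-ene, via chloroethynyl ether 14 (not isolated), via lithium acetylide 15 (not isolated)
Conditions: n-BuLi (2.5 equiv), THF, −78 → −40 °C; then H2O, −78 °C
Reagents that add atoms: none
Why: n-BuLi dehydrochlorinates the dichlorovinyl ether to the chloroalkynyl ether and then exchanges Cl for Li (Greene ynol ether synthesis), the primary alkyl chloride and the silyl ethers being inert at ≤ −40 °C; protonation gives the terminal aryl ynol ether, kinetically shielded by its two ortho silyloxy groups.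

Step 8
Reactants: 16 (1R,8Z)-1-[3,5-bis(tert-butyldimethylsilyloxy)-4-(ethynyloxy)phenyl]-1-(tert-butyldimethylsilyloxy)-14-chlorotetradec-8-ene, 17 3-ethoxycyclobut-2-en-1-one
Product: 21 3-{(6Z,14R)-14-[3,5-bis(tert-butyldimethylsilyloxy)-4-(ethynyloxy)phenyl]-14-(tert-butyldimethylsilyloxy)tetradec-6-en-1-yl}cyclobut-2-en-1-one, via alkynylmagnesium chloride 18 (not isolated), via bis(chloromagnesium) reagent 19 (not isolated), via chloromagnesium alkoxide 20 (not isolated)
Conditions: i-PrMgCl (1.05 equiv), THF, 0 °C; Mg (I2-activated), THF, 55 °C; then 17 (1.0 equiv), −78 °C; 0.5 M HCl, 0 °C, 10 min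
Reagents that add atoms: none
Why: Once the alkyne C–H is masked as its magnesium acetylide, Mg insertion into the primary C–Cl bond gives an alkyl Grignard end that adds 1,2 to the vinylogous ester far faster than the alkynyl–Mg end; brief dilute acid then converts the 3-ethoxycyclobutenol into the 3-alkylcyclobutenone with loss of ethanol (Stork–Danheiser alkoxyenone transposition), while the aryl ynol ether, which hydrates orders of magnitude more slowly, is only reprotonated.

Step 9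
Reactants: 21 3-{(6Z,14R)-14-[3,5-bis(tert-butyldimethylsilyloxy)-4-(ethynyloxy)phenyl]-14-(tert-butyldimethylsilyloxy)tetradec-6-en-1-yl}cyclobut-2-en-1-one
Product: 27 target CNP0316989.2 [(R)-carbinol; (Z)-alkene], via vinylketene 22 (not isolated), via macrocyclic vinylcyclobutenone 23 (not isolated), via dienylketene 24 (not isolated), via cyclohexadienone 25 (not isolated), via tris-TBS macrocycle 26 (not isolated)
Conditions: PhMe (0.5 mM final, syringe-pump addition), BHT (cat.), 110 °C, 24 h; concentrate; then Bu4NF, THF, 0 °C → rt; AcOH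
Reagents that add atoms: none
Why: Proposed new method: a macrocyclising, intramolecular version of the Danheiser cyclobutenone–heteroalkyne benzannulation (closest known chemistry: the intermolecular reaction of 3-alkylcyclobutenones with alkoxy- and siloxyalkynes) — reversible 4π opening gives a vinylketene that either recloses harmlessly or is trapped by the tethered aryl ynol ether in a regioselective [2+2] (ketene carbon to the terminal alkyne carbon) that closes the 22-membered ring, after which 4π opening, 6π electrocyclisation and tautomerisation of the 4-vinylcyclobutenone give the 3-aryloxy-5-alkylphenol ring A, so arene and macrocycle form in one operation with the carbinol and the (Z)-alkene untouched; fluoride then removes the three silyl groups.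

## Compound list

1 | 1-bromo-6-chlorohexane | ClCCCCCCBr | starting material
2 | (6-chlorohexyl)triphenylphosphonium bromide | ClCCCCCC[P+](c1ccccc1)(c1ccccc1)c1ccccc1.[Br-] | intermediate
3 | ethyl 7-bromoheptanoate | CCOC(=O)CCCCCCBr | starting material
4 | 7-bromoheptanal | O=CCCCCCCBr | intermediate
5 | (6-chlorohexylidene)triphenylphosphorane (ylide) | ClCCCCCC=P(c1ccccc1)(c1ccccc1)c1ccccc1 | intermediate
6 | (Z)-13-bromo-1-chlorotridec-6-ene | ClCCCCC/C=C\CCCCCCBr | intermediate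
7 | 3,4,5-trihydroxybenzaldehyde | O=Cc1cc(O)c(O)c(O)c1 | starting material
8 | 4-[(E)-1,2-dichloroethenyloxy]-3,5-dihydroxybenzaldehyde | Cl/C=C(/Cl)Oc1c(O)cc(C=O)cc1O | intermediate
9 | 3,5-bis(tert-butyldimethylsilyloxy)-4-[(E)-1,2-dichloroethenyloxy]benzaldehyde | Cl/C=C(/Cl)Oc1c(O[Si](C)(C)C(C)(C)C)cc(C=O)cc1O[Si](C)(C)C(C)(C)C | intermediate
10 | [(Z)-13-chlorotridec-7-en-1-yl]magnesium bromide | ClCCCCC/C=C\CCCCCC[Mg]Br | intermediate
11 | [(Z)-13-chlorotridec-7-en-1-yl]titanium triisopropoxide | ClCCCCC/C=C\CCCCCC[Ti](OC(C)C)(OC(C)C)OC(C)C | intermediate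
12 | (1R,8Z)-1-{3,5-bis(TBS-oxy)-4-[(E)-1,2-dichloroethenyloxy]phenyl}-14-chlorotetradec-8-en-1-ol | Cl/C=C(/Cl)Oc1c(O[Si](C)(C)C(C)(C)C)cc(cc1O[Si](C)(C)C(C)(C)C)[C@H](O)CCCCCC/C=C\CCCCCCl | intermediate
13 | TBS ether of 12, (1R,8Z) | Cl/C=C(/Cl)Oc1c(O[Si](C)(C)C(C)(C)C)cc(cc1O[Si](C)(C)C(C)(C)C)[C@H](O[Si](C)(C)C(C)(C)C)CCCCCC/C=C\CCCCCCl | intermediate
14 | as 13 with a chloroethynyloxy group (ArO–C≡C–Cl) in place of the dichloroethenyloxy group, (1R,8Z) | ClC#COc1c(O[Si](C)(C)C(C)(C)C)cc(cc1O[Si](C)(C)C(C)(C)C)[C@H](O[Si](C)(C)C(C)(C)C)CCCCCC/C=C\CCCCCCl | intermediate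
15 | lithium acetylide ArO–C≡C–Li corresponding to 14, (1R,8Z) | [Li]C#COc1c(O[Si](C)(C)C(C)(C)C)cc(cc1O[Si](C)(C)C(C)(C)C)[C@H](O[Si](C)(C)C(C)(C)C)CCCCCC/C=C\CCCCCCl | intermediate
16 | (1R,8Z)-1-[3,5-bis(TBS-oxy)-4-(ethynyloxy)phenyl]-1-(TBS-oxy)-14-chlorotetradec-8-ene | C#COc1c(O[Si](C)(C)C(C)(C)C)cc(cc1O[Si](C)(C)C(C)(C)C)[C@H](O[Si](C)(C)C(C)(C)C)CCCCCC/C=C\CCCCCCl | intermediate
17 | 3-ethoxycyclobut-2-en-1-one | CCOC1=CC(=O)C1 | starting material
18 | chloromagnesium acetylide of 16 (ArO–C≡C–MgCl), (1R,8Z) | Cl[Mg]C#COc1c(O[Si](C)(C)C(C)(C)C)cc(cc1O[Si](C)(C)C(C)(C)C)[C@H](O[Si](C)(C)C(C)(C)C)CCCCCC/C=C\CCCCCCl | intermediate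
19 | as 18 with the chain-end C–Cl converted to C–MgCl, (1R,8Z) | Cl[Mg]C#COc1c(O[Si](C)(C)C(C)(C)C)cc(cc1O[Si](C)(C)C(C)(C)C)[C@H](O[Si](C)(C)C(C)(C)C)CCCCCC/C=C\CCCCCC[Mg]Cl | intermediate
20 | as 18 with the chain end bonded to C1 of a 3-ethoxy-1-(chloromagnesiooxy)cyclobut-2-ene (new carbinol carbon unassigned) | Cl[Mg]C#COc1c(O[Si](C)(C)C(C)(C)C)cc(cc1O[Si](C)(C)C(C)(C)C)[C@H](O[Si](C)(C)C(C)(C)C)CCCCCC/C=C\CCCCCC1(O[Mg]Cl)C=C(OCC)C1 | intermediate
21 | 3-{(6Z,14R)-14-[3,5-bis(TBS-oxy)-4-(ethynyloxy)phenyl]-14-(TBS-oxy)tetradec-6-en-1-yl}cyclobut-2-en-1-one | C#COc1c(O[Si](C)(C)C(C)(C)C)cc(cc1O[Si](C)(C)C(C)(C)C)[C@H](O[Si](C)(C)C(C)(C)C)CCCCCC/C=C\CCCCCC1=CC(=O)C1 | intermediate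
22 | vinylketene: 21 with the cyclobutenone opened to –C(=CH2)–CH=C=O | C#COc1c(O[Si](C)(C)C(C)(C)C)cc(cc1O[Si](C)(C)C(C)(C)C)[C@H](O[Si](C)(C)C(C)(C)C)CCCCCC/C=C\CCCCCC(=C)C=C=O | intermediate
23 | macrocyclic 4-(alk-1-en-2-yl)-3-aryloxycyclobut-2-en-1-one from the [2+2] of 22 (ring C4 unassigned; (R)-carbinol, (Z)-alkene) | O=C1C=C2Oc3c(O[Si](C)(C)C(C)(C)C)cc(cc3O[Si](C)(C)C(C)(C)C)[C@H](O[Si](C)(C)C(C)(C)C)CCCCCC/C=C\CCCCCC(=C)C12 | intermediate
24 | macrocyclic dienylketene from ring opening of 23 | O=C=CC1Oc2c(O[Si](C)(C)C(C)(C)C)cc(cc2O[Si](C)(C)C(C)(C)C)[C@H](O[Si](C)(C)C(C)(C)C)CCCCCC/C=C\CCCCCC(=C)C=1 | intermediate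
25 | macrocyclic 3-aryloxy-5-alkylcyclohexa-2,4-dien-1-one (keto tautomer of 26) | O=C1CC2=CC(=C1)Oc1c(O[Si](C)(C)C(C)(C)C)cc(cc1O[Si](C)(C)C(C)(C)C)[C@H](O[Si](C)(C)C(C)(C)C)CCCCCC/C=C\CCCCC2 | intermediate
26 | tris-TBS ether of the target (ring-A phenol free; ring-B phenols and carbinol silylated), (R,Z) | Oc1cc2cc(c1)Oc1c(O[Si](C)(C)C(C)(C)C)cc(cc1O[Si](C)(C)C(C)(C)C)[C@H](O[Si](C)(C)C(C)(C)C)CCCCCC/C=C\CCCCC2 | intermediate
27 | CNP0316989.2: 22-membered diaryl ether macrocycle; ring A 3-aryloxy-5-alkylphenol, ring B 4-aryloxy-3,5-dihydroxyphenyl, bridge ArB–CH(OH)–(CH2)6–CH=CH–(CH2)5–ArA with (R)-carbinol and (Z)-alkene | Oc1cc2cc(c1)Oc1c(O)cc(cc1O)[C@H](O)CCCCCC/C=C\CCCCC2 | target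

## Step count and risks

Total steps: 9. Longest linear sequence: 7 (steps 2, 3, 5, 6, 7, 8, 9).

**Most likely to fail, first: step 9.** The 22-membered ring closure must beat oligomerisation, and the terminal aryl ynol ether must survive hours at 110 °C. The fallback sets out from 15. The lithium acetylide is quenched with Me3SiCl instead of water to give the storable C-trimethylsilyl ynol ether chloride F1. Direct Mg insertion (no alkyne proton to mask) gives the alkylmagnesium chloride F2, which adds to 17 and is hydrolysed as in step 8 to the silyl-capped cyclobutenone F3. This robust alkyne tolerates xylene at 140 °C and longer times, and the β-silicon effect reinforces the [2+2] regiochemistry, giving the macrocyclic 2-(trimethylsilyl)phenol F4 (silicon between OH and OAr on ring A). Ipso-protodesilylation of that very electron-rich position (CF3CO2H cat., wet CH2Cl2, 0 °C) comes back to the route at 26, which is desilylated with Bu4NF as in step 9.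

**Second: step 8.** Mg insertion into the alkyl chloride may be sluggish, and the acetylide end may not stay innocent at 55 °C. The fallback sets out from 16. Halide exchange (NaI, NaHCO3, acetone, 45 °C) gives the primary iodide F5. MeLi (1.0 equiv, −78 °C) removes the alkyne proton, and t-BuLi (2.1 equiv, Et2O/pentane, −78 °C) then effects iodine–lithium exchange to the dilithio compound F6. Its alkyllithium end adds to 17 at −78 °C, and the same 10-minute dilute-acid hydrolysis comes back to the route at 21.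

**Third: step 5.** The long functionalised Grignard reagent may give insufficient ee or conversion in the catalytic alkylation. The fallback sets out from 9 and 10. Uncatalysed addition of 10 to 9 (THF, −78 °C; 1 M HCl work-up) gives the racemic carbinol F7, and Dess–Martin oxidation gives the aryl ketone F8. Corey–Bakshi–Shibata reduction with (S)-2-methyl-CBS-oxazaborolidine and BH3·SMe2 (aryl as the large group) delivers the (R)-alcohol and comes back to the route at 12.

## Further compounds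

F1 | step 9 | (1R,8Z)-1-{3,5-bis(TBS-oxy)-4-[(trimethylsilyl)ethynyloxy]phenyl}-1-(TBS-oxy)-14-chlorotetradec-8-ene | C[Si](C)(C)C#COc1c(O[Si](C)(C)C(C)(C)C)cc(cc1O[Si](C)(C)C(C)(C)C)[C@H](O[Si](C)(C)C(C)(C)C)CCCCCC/C=C\CCCCCCl
F2 | step 9 | alkylmagnesium chloride from F1 (chain-end C–MgCl) | C[Si](C)(C)C#COc1c(O[Si](C)(C)C(C)(C)C)cc(cc1O[Si](C)(C)C(C)(C)C)[C@H](O[Si](C)(C)C(C)(C)C)CCCCCC/C=C\CCCCCC[Mg]Cl
F3 | step 9 | 3-{(6Z,14R)-14-[3,5-bis(TBS-oxy)-4-((trimethylsilyl)ethynyloxy)phenyl]-14-(TBS-oxy)tetradec-6-en-1-yl}cyclobut-2-en-1-one | C[Si](C)(C)C#COc1c(O[Si](C)(C)C(C)(C)C)cc(cc1O[Si](C)(C)C(C)(C)C)[C@H](O[Si](C)(C)C(C)(C)C)CCCCCC/C=C\CCCCCC1=CC(=O)C1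
F4 | step 9 | 26 carrying SiMe3 on the ring-A carbon between C–OH and C–OAr, (R,Z) | Oc1cc2cc(c1[Si](C)(C)C)Oc1c(O[Si](C)(C)C(C)(C)C)cc(cc1O[Si](C)(C)C(C)(C)C)[C@H](O[Si](C)(C)C(C)(C)C)CCCCCC/C=C\CCCCC2
F5 | step 8 | (1R,8Z)-1-[3,5-bis(TBS-oxy)-4-(ethynyloxy)phenyl]-1-(TBS-oxy)-14-iodotetradec-8-ene | C#COc1c(O[Si](C)(C)C(C)(C)C)cc(cc1O[Si](C)(C)C(C)(C)C)[C@H](O[Si](C)(C)C(C)(C)C)CCCCCC/C=C\CCCCCI
F6 | step 8 | dilithio compound from F5 (ArO–C≡C–Li and chain-end C–Li) | [Li]C#COc1c(O[Si](C)(C)C(C)(C)C)cc(cc1O[Si](C)(C)C(C)(C)C)[C@H](O[Si](C)(C)C(C)(C)C)CCCCCC/C=C\CCCCC[Li]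
F7 | step 5 | racemic (8Z)-1-{3,5-bis(TBS-oxy)-4-[(E)-1,2-dichloroethenyloxy]phenyl}-14-chlorotetradec-8-en-1-ol | Cl/C=C(/Cl)Oc1c(O[Si](C)(C)C(C)(C)C)cc(cc1O[Si](C)(C)C(C)(C)C)C(O)CCCCCC/C=C\CCCCCCl
F8 | step 5 | (8Z)-1-{3,5-bis(TBS-oxy)-4-[(E)-1,2-dichloroethenyloxy]phenyl}-14-chlorotetradec-8-en-1-one | Cl/C=C(/Cl)Oc1c(O[Si](C)(C)C(C)(C)C)cc(cc1O[Si](C)(C)C(C)(C)C)C(=O)CCCCCC/C=C\CCCCCCl
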